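## Retrosynthetic overview

1. Ring B goes on last: a rhodium-catalysed asymmetric 1,4-addition of resorcinol-derived arylboronic acid 25 to chromone 20 sets 2S, followed by chelation-controlled 5-O-demethylation and MOM removal.
2. Ring C (the pyranone) is closed on ring A from acetophenone 18 through the one oxygen carried as a MOM ether, which places the ring oxygen next to the side chain.
3. Side chain: a ring-expanding conjunctive coupling (1,2-shift of carbon from boron to carbon, oxaborolane to oxaborinane) joins aryl bromide 7, a vinyl unit and the five-carbon alcohol fragment and sets the side-chain R centre; a Zweifel 1,2-shift then replaces boron by isopropenyl.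
4. Ring A comes from resorcinol (methylation, C–H borylation/oxidation, MOM ether, ortho-lithiation/bromination); ring B comes from resorcinol too.
5. Ring order: ring A (bought) → temporary boron heterocycle (five-, six-, then seven-membered, then opened) → ring C → ring B attached.

Assumption: the target is read as 2S in the chromanone and R in the side chain; in steps 6 and 12 the ligand antipode is the one found in a test run to give these centres, and vinyllithium and isopropenyllithium are used as separately prepared stock solutions.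

## Route

Step 1
Reactants: 1 resorcinol
Product: 2 1,3-dimethoxybenzene
Conditions: MeI, K2CO3, acetone, reflux
Reagents that add atoms: iodomethane, CI
Why: Williamson O-methylation of two equivalent phenols, so no selectivity question arises.

Step 2
Reactants: 2 1,3-dimethoxybenzene
Product: 4 3,5-dimethoxyphenol, via aryl pinacol boronate 3 (not isolated)
Conditions: HBpin, [Ir(OMe)(cod)]2 (1 mol %), dtbpy, THF, 60 °C; then H2O2, NaOH aq, 0 °C → rt
Reagents that add atoms: pinacolborane, [H]B1OC(C)(C)C(C)(C)O1 (boron held only in 3); hydrogen peroxide, OO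
Why: Sterically governed iridium-catalysed C–H borylation goes to C5, the only position with no ortho substituent, and one-pot boronate oxidation gives the phenol.

Step 3
Reactants: 4 3,5-dimethoxyphenol
Product: 5 1,3-dimethoxy-5-(methoxymethoxy)benzene
Conditions: MOMCl, i-Pr2NEt, CH2Cl2, 0 °C → rt
Reagents that add atoms: chloromethyl methyl ether, COCCl
Why: O-alkylation to the MOM acetal, which is the strongest ortho-directing group on the ring and marks this oxygen as the future ring oxygen.

Step 4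
Reactants: 5 1,3-dimethoxy-5-(methoxymethoxy)benzene
Product: 7 2-bromo-1,5-dimethoxy-3-(methoxymethoxy)benzene, via aryllithium 6 (not isolated)
Conditions: n-BuLi, TMEDA, THF, 0 °C; BrCF2CF2Br, −78 °C
Reagents that add atoms: n-butyllithium, [Li]CCCC (lithium held only in 6); 1,2-dibromotetrafluoroethane, FC(F)(Br)C(F)(F)Br
Why: Directed ortho-metalation next to OMOM (two equivalent sites between OMOM and OMe, preferred over the site between the two OMe groups), then electrophilic bromination of the aryllithium.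

Step 5
Reactants: 8 2-methylbut-3-en-2-ol
Product: 10 2-methoxy-5,5-dimethyl-1,2-oxaborolane, via oxaborolane hydride 9 (not isolated)
Conditions: BH3·SMe2 (1.05 equiv), THF, 0 °C → rt (slow addition of 8); MeOH; distillation
Reagents that add atoms: borane dimethyl sulfide, C[S+](C)[BH3-]; methanol, CO
Why: Anti-Markovnikov hydroboration of the terminal alkene with intramolecular B–H/O–H dehydrocoupling closes the five-membered oxaborolane (known behaviour of allylic alcohols in hydroboration), and methanolysis caps boron.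

Step 6
Reactants: 10 2-methoxy-5,5-dimethyl-1,2-oxaborolane; 7 2-bromo-1,5-dimethoxy-3-(methoxymethoxy)benzene
Product: 15 (5R)-5-{[2,4-dimethoxy-6-(methoxymethoxy)phenyl]methyl}-2,6-dimethylhept-6-en-2-ol, via vinyl borate complex 11 (not isolated), via ring-expanded boronic ester 12 (not isolated), via isopropenyl borate complex 13 (not isolated), via iodo oxaborepane 14 (not isolated)
Conditions: 10 (1.3 equiv), vinyllithium, THF, −78 °C → rt; 7, Pd(OAc)2 (3 mol %), (Rp,Rp)-MandyPhos Fe[C5H3(PPh2)CH(NMe2)Ph]2 (3.6 mol %), NaOTf, THF, 60 °C; −78 °C, isopropenyllithium; I2, MeOH; NaOMe, −78 → 0 °C; H2O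
Reagents that add atoms: vinyllithium, [Li]C=C; isopropenyllithium, [Li]C(C)=C; iodine, II (held only in 14)
Why: Proposed new method: a ring-expanding conjunctive cross-coupling in which the arylpalladium cation from 7 (divalent palladium, formed by oxidative addition to zerovalent palladium) binds the vinyl group of four-coordinate borate 11 and triggers an anti 1,2-shift of the ring carbon from boron to the neighbouring vinyl carbon (five-membered oxaborolane to six-membered oxaborinane), C–aryl reductive elimination then gives 12 with the R carbon centre set by the chiral bisphosphine (boron in 11 is stereogenic but equilibrates by methoxide exchange), and the known Zweifel sequence in the same flask (second 1,2-shift with retention to 14, then anti elimination of boron and iodide) turns C–B into C–isopropenyl and frees the tertiary alcohol; the closest known reaction is the conjunctive coupling of acyclic vinyl pinacol boronate complexes, not yet shown for a cyclic alkoxy boronate whose migrating carbon is tethered to the boron-bound oxygen.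

Step 7
Reactants: 15 (5R)-5-{[2,4-dimethoxy-6-(methoxymethoxy)phenyl]methyl}-2,6-dimethylhept-6-en-2-ol
Product: 18 1-{3-[(2R)-5-hydroxy-5-methyl-2-(prop-1-en-2-yl)hexyl]-4,6-dimethoxy-2-(methoxymethoxy)phenyl}ethan-1-one, via dilithiated arene 16 (not isolated), via lithium hemiaminal adduct 17 (not isolated)
Conditions: n-BuLi (2.3 equiv), THF, −20 → 0 °C; MeC(O)N(OMe)Me, −78 → 0 °C; H2O
Reagents that add atoms: n-butyllithium, [Li]CCCC (lithium held only in 16 and 17); N-methoxy-N-methylacetamide, CC(=O)N(C)OC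
Why: Second directed ortho-metalation (after alkoxide formation, OMOM directs to its one free ortho site between OMOM and OMe) followed by Weinreb ketone synthesis, where the chelated adduct stops at the ketone.

Step 8
Reactants: 18 1-{3-[(2R)-5-hydroxy-5-methyl-2-(prop-1-en-2-yl)hexyl]-4,6-dimethoxy-2-(methoxymethoxy)phenyl}ethan-1-one
Product: 20 8-[(2R)-5-hydroxy-5-methyl-2-(prop-1-en-2-yl)hexyl]-5,7-dimethoxy-4H-chromen-4-one, via enaminone 19 (not isolated)
Conditions: Me2NCH(OMe)2, toluene, 100 °C; evaporate; HCl (1 M in MeOH), 0 °C → rt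
Reagents that add atoms: N,N-dimethylformamide dimethyl acetal, COC(OC)N(C)C
Why: Standard chromone synthesis (enaminone formation, then acid-induced MOM loss and addition–elimination); only the MOM oxygen can close the ring, which fixes the side chain at C8 and leaves the 5-OMe.

Step 9
Reactants: 1 resorcinol
Product: 21 1,3-bis(methoxymethoxy)benzene
Conditions: MOMCl (2.4 equiv), i-Pr2NEt, CH2Cl2, 0 °C → rt
Reagents that add atoms: chloromethyl methyl ether, COCCl
Why: Double O-alkylation to the bis-MOM ether, which protects ring B through the organometallic steps.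

Step 10
Reactants: 21 1,3-bis(methoxymethoxy)benzene
Product: 22 1-bromo-2,4-bis(methoxymethoxy)benzene
Conditions: NBS, MeCN, 0 °C
Reagents that add atoms: N-bromosuccinimide, O=C1CCC(=O)N1Br
Why: Electrophilic aromatic bromination at C4 (para to one ether, ortho to the other), the most activated unshielded position.

Step 11
Reactants: 22 1-bromo-2,4-bis(methoxymethoxy)benzene
Product: 25 [2,4-bis(methoxymethoxy)phenyl]boronic acid, via aryllithium 23 (not isolated), via lithium triisopropoxyborate 24 (not isolated)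
Conditions: n-BuLi, THF, −78 °C; B(OiPr)3, −78 °C → rt; H2O (pH about 6)
Reagents that add atoms: n-butyllithium, [Li]CCCC (lithium held only in 23 and 24); triisopropyl borate, CC(C)OB(OC(C)C)OC(C)C; water, O
Why: Lithium–bromine exchange, borylation of the aryllithium and mild hydrolysis that keeps the MOM ethers.

Step 12
Reactants: 20 8-[(2R)-5-hydroxy-5-methyl-2-(prop-1-en-2-yl)hexyl]-5,7-dimethoxy-4H-chromen-4-one; 25 [2,4-bis(methoxymethoxy)phenyl]boronic acid
Product: 26 (2S)-2-[2,4-bis(methoxymethoxy)phenyl]-8-[(2R)-5-hydroxy-5-methyl-2-(prop-1-en-2-yl)hexyl]-5,7-dimethoxy-2,3-dihydro-4H-chromen-4-one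
Conditions: [RhCl(C2H4)2]2 (2.5 mol %), MeO-F12-BIPHEP (antipode giving 2S, 5.5 mol %), KOH (0.2 equiv), toluene/H2O, 25 °C
Reagents that add atoms: none
Why: Hayashi–Miyaura asymmetric 1,4-addition, in which the aryl–rhodium species with the electron-poor chiral bisphosphine adds to C2 of the chromone from one face and the rhodium enolate is protonated, giving 2S (this reaction type is established for 5,7-dimethoxychromone, and the remote side-chain centre does not interfere).

Step 13
Reactants: 26 (2S)-2-[2,4-bis(methoxymethoxy)phenyl]-8-[(2R)-5-hydroxy-5-methyl-2-(prop-1-en-2-yl)hexyl]-5,7-dimethoxy-2,3-dihydro-4H-chromen-4-one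
Product: 27 (2S)-2-[2,4-bis(methoxymethoxy)phenyl]-5-hydroxy-8-[(2R)-5-hydroxy-5-methyl-2-(prop-1-en-2-yl)hexyl]-7-methoxy-2,3-dihydro-4H-chromen-4-one
Conditions: MgI2·OEt2 (3 equiv), toluene/Et2O, 50 °C
Reagents that add atoms: none
Why: Chelation-controlled ether cleavage, where magnesium held between the C4 carbonyl and the 5-methoxy oxygen activates only that methyl for SN2 attack by iodide, leaving the 7-OMe, the alkene and C2 untouched.

Step 14
Reactants: 27 (2S)-2-[2,4-bis(methoxymethoxy)phenyl]-5-hydroxy-8-[(2R)-5-hydroxy-5-methyl-2-(prop-1-en-2-yl)hexyl]-7-methoxy-2,3-dihydro-4H-chromen-4-one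
Product: 28 (2S)-2-(2,4-dihydroxyphenyl)-5-hydroxy-8-[(2R)-5-hydroxy-5-methyl-2-(prop-1-en-2-yl)hexyl]-7-methoxy-2,3-dihydro-4H-chromen-4-one (CNP0106344.1)
Conditions: HCl (1 M), MeOH/THF, 25 °C
Reagents that add atoms: none
Why: Acid-catalysed transacetalisation removes both aryl MOM groups under conditions mild enough for the isopropenyl group, the tertiary alcohol and the C2 centre.

## Compound list

1 | resorcinol | Oc1cccc(O)c1 | starting material
2 | 1,3-dimethoxybenzene | COc1cccc(OC)c1 | intermediate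
3 | 2-(3,5-dimethoxyphenyl)-4,4,5,5-tetramethyl-1,3,2-dioxaborolane | COc1cc(OC)cc(c1)B1OC(C)(C)C(C)(C)O1 | intermediate
4 | 3,5-dimethoxyphenol | COc1cc(O)cc(OC)c1 | intermediate
5 | 1,3-dimethoxy-5-(methoxymethoxy)benzene | COCOc1cc(OC)cc(OC)c1 | intermediate
6 | [2,4-dimethoxy-6-(methoxymethoxy)phenyl]lithium | [Li]c1c(OC)cc(OC)cc1OCOC | intermediate
7 | 2-bromo-1,5-dimethoxy-3-(methoxymethoxy)benzene | COCOc1cc(OC)cc(OC)c1Br | intermediate
8 | 2-methylbut-3-en-2-ol | C=CC(C)(C)O | starting material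
9 | 5,5-dimethyl-1,2-oxaborolane (B–H) | [BH]1CCC(C)(C)O1 | intermediate
10 | 2-methoxy-5,5-dimethyl-1,2-oxaborolane | COB1CCC(C)(C)O1 | intermediate
11 | lithium 2-ethenyl-2-methoxy-5,5-dimethyl-1,2-oxaborolan-2-uide | [Li+].C=C[B-]1(OC)CCC(C)(C)O1 | intermediate
12 | (3R)-3-{[2,4-dimethoxy-6-(methoxymethoxy)phenyl]methyl}-2-methoxy-6,6-dimethyl-1,2-oxaborinane | COB1OC(C)(C)CC[C@@H]1Cc1c(OC)cc(OC)cc1OCOC | intermediate
13 | lithium (3R)-3-{[2,4-dimethoxy-6-(methoxymethoxy)phenyl]methyl}-2-methoxy-6,6-dimethyl-2-(prop-1-en-2-yl)-1,2-oxaborinan-2-uide | [Li+].C=C(C)[B-]1(OC)OC(C)(C)CC[C@@H]1Cc1c(OC)cc(OC)cc1OCOC | intermediate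
14 | (4R)-4-{[2,4-dimethoxy-6-(methoxymethoxy)phenyl]methyl}-3-(iodomethyl)-2-methoxy-3,7,7-trimethyl-1,2-oxaborepane (both C3 epimers) | COB1OC(C)(C)CC[C@H](Cc2c(OC)cc(OC)cc2OCOC)C1(C)CI | intermediate
15 | (5R)-5-{[2,4-dimethoxy-6-(methoxymethoxy)phenyl]methyl}-2,6-dimethylhept-6-en-2-ol | C=C(C)[C@H](CCC(C)(C)O)Cc1c(OC)cc(OC)cc1OCOC | intermediate
16 | dilithium salt of 15 (aryl C–Li ortho to OMOM, tertiary O–Li) | C=C(C)[C@H](CCC(C)(C)O[Li])Cc1c(OC)cc(OC)c([Li])c1OCOC | intermediate
17 | dilithium salt of the N-methoxy-N-methyl hemiaminal adduct of 16 | C=C(C)[C@H](CCC(C)(C)O[Li])Cc1c(OC)cc(OC)c(C(C)(O[Li])N(C)OC)c1OCOC | intermediate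
18 | 1-{3-[(2R)-5-hydroxy-5-methyl-2-(prop-1-en-2-yl)hexyl]-4,6-dimethoxy-2-(methoxymethoxy)phenyl}ethan-1-one | C=C(C)[C@H](CCC(C)(C)O)Cc1c(OC)cc(OC)c(C(C)=O)c1OCOC | intermediate
19 | (2E)-3-(dimethylamino)-1-{3-[(2R)-5-hydroxy-5-methyl-2-(prop-1-en-2-yl)hexyl]-4,6-dimethoxy-2-(methoxymethoxy)phenyl}prop-2-en-1-one | C=C(C)[C@H](CCC(C)(C)O)Cc1c(OC)cc(OC)c(C(=O)/C=C/N(C)C)c1OCOC | intermediate
20 | 8-[(2R)-5-hydroxy-5-methyl-2-(prop-1-en-2-yl)hexyl]-5,7-dimethoxy-4H-chromen-4-one | C=C(C)[C@H](CCC(C)(C)O)Cc1c(OC)cc(OC)c2c1OC=CC2=O | intermediate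
21 | 1,3-bis(methoxymethoxy)benzene | COCOc1cccc(OCOC)c1 | intermediate
22 | 1-bromo-2,4-bis(methoxymethoxy)benzene | COCOc1ccc(Br)c(OCOC)c1 | intermediate
23 | [2,4-bis(methoxymethoxy)phenyl]lithium | [Li]c1ccc(OCOC)cc1OCOC | intermediate
24 | lithium [2,4-bis(methoxymethoxy)phenyl]tri(propan-2-yloxy)borate | [Li+].CC(C)O[B-](OC(C)C)(OC(C)C)c1ccc(OCOC)cc1OCOC | intermediate
25 | [2,4-bis(methoxymethoxy)phenyl]boronic acid | OB(O)c1ccc(OCOC)cc1OCOC | intermediate
26 | (2S)-2-[2,4-bis(methoxymethoxy)phenyl]-8-[(2R)-5-hydroxy-5-methyl-2-(prop-1-en-2-yl)hexyl]-5,7-dimethoxy-2,3-dihydro-4H-chromen-4-one | C=C(C)[C@H](CCC(C)(C)O)Cc1c(OC)cc(OC)c2c1O[C@H](c1ccc(OCOC)cc1OCOC)CC2=O | intermediate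
27 | (2S)-2-[2,4-bis(methoxymethoxy)phenyl]-5-hydroxy-8-[(2R)-5-hydroxy-5-methyl-2-(prop-1-en-2-yl)hexyl]-7-methoxy-2,3-dihydro-4H-chromen-4-one | C=C(C)[C@H](CCC(C)(C)O)Cc1c(OC)cc(O)c2c1O[C@H](c1ccc(OCOC)cc1OCOC)CC2=O | intermediate
28 | (2S)-2-(2,4-dihydroxyphenyl)-5-hydroxy-8-[(2R)-5-hydroxy-5-methyl-2-(prop-1-en-2-yl)hexyl]-7-methoxy-2,3-dihydro-4H-chromen-4-one | C=C(C)[C@H](CCC(C)(C)O)Cc1c(OC)cc(O)c2c1O[C@H](c1ccc(O)cc1O)CC2=O | target

## Step count and risks

Total step count: 14. Longest linear sequence: 10 steps (steps 1, 2, 3, 4, 6, 7, 8, 12, 13, 14).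

**Step 6 (the proposed new step).** The cyclic methoxy borate may transfer its vinyl group directly to palladium, lose methoxide before the shift, or give low enantioselectivity, and the di-ortho-alkoxy aryl bromide is slow in oxidative addition. The fallback uses known chemistry, sets out from 8 and 7, and comes back at 15. Compound 8 is silylated (TESCl, imidazole) to triethyl[(2-methylbut-3-en-2-yl)oxy]silane F1. F1 is hydroborated (HBpin, [IrCl(cod)]2, dppe) to triethyl{[2-methyl-4-(4,4,5,5-tetramethyl-1,3,2-dioxaborolan-2-yl)butan-2-yl]oxy}silane F2. F2 is treated with vinyllithium and coupled with 7 under the established acyclic conjunctive conditions (Pd(OAc)2, MandyPhos, NaOTf, THF, 60 °C) to triethyl{[(5R)-6-[2,4-dimethoxy-6-(methoxymethoxy)phenyl]-2-methyl-5-(4,4,5,5-tetramethyl-1,3,2-dioxaborolan-2-yl)hexan-2-yl]oxy}silane F3. A separate Zweifel olefination (isopropenyllithium; I2, MeOH; NaOMe) gives triethyl{[(5R)-5-{[2,4-dimethoxy-6-(methoxymethoxy)phenyl]methyl}-2,6-dimethylhept-6-en-2-yl]oxy}silane F4, and tetrabutylammonium fluoride in THF then gives 15.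

**Step 12.** The ortho-alkoxy arylboronic acid may protodeboronate or add slowly, and the base may open the flavanone. The fallback sets out from 18 and 22 and comes back at 26. Mild methanolic HCl removes the ketone-flanked MOM group of 18 to give 1-{2-hydroxy-3-[(2R)-5-hydroxy-5-methyl-2-(prop-1-en-2-yl)hexyl]-4,6-dimethoxyphenyl}ethan-1-one F5. Bromide 22 is converted (n-BuLi, then DMF) into 2,4-bis(methoxymethoxy)benzaldehyde F6. Claisen–Schmidt condensation of F5 with F6 (KOH, EtOH) gives (2E)-3-[2,4-bis(methoxymethoxy)phenyl]-1-{2-hydroxy-3-[(2R)-5-hydroxy-5-methyl-2-(prop-1-en-2-yl)hexyl]-4,6-dimethoxyphenyl}prop-2-en-1-one F7. Oxa-Michael ring closure (NaOAc, EtOH, reflux) through the only free phenol gives 26 together with its C2 epimer, (2R)-2-[2,4-bis(methoxymethoxy)phenyl]-8-[(2R)-5-hydroxy-5-methyl-2-(prop-1-en-2-yl)hexyl]-5,7-dimethoxy-2,3-dihydro-4H-chromen-4-one F8. The two are diastereomers, are separated by chromatography, and F8 is recycled by re-equilibration under the same conditions.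

**Step 13.** The Lewis acid may ionise the C2–O bond next to the electron-rich ring B (loss of 2S) or attack the side chain. The fallback sets out from 20 and comes back at 27. The demethylation is moved to the chromone, which has no C2 centre to lose: MgI2·OEt2 on 20 gives 5-hydroxy-8-[(2R)-5-hydroxy-5-methyl-2-(prop-1-en-2-yl)hexyl]-7-methoxy-4H-chromen-4-one F9. The rhodium-catalysed addition of 25 is then run on F9 under the conditions of step 12 and gives 27 directly; whether that addition tolerates the free 5-hydroxyl is untested here.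

## Further compounds

F1 | step 6 | triethyl[(2-methylbut-3-en-2-yl)oxy]silane | C=CC(C)(C)O[Si](CC)(CC)CC
F2 | step 6 | triethyl{[2-methyl-4-(4,4,5,5-tetramethyl-1,3,2-dioxaborolan-2-yl)butan-2-yl]oxy}silane | CC[Si](CC)(CC)OC(C)(C)CCB1OC(C)(C)C(C)(C)O1
F3 | step 6 | triethyl{[(5R)-6-[2,4-dimethoxy-6-(methoxymethoxy)phenyl]-2-methyl-5-(4,4,5,5-tetramethyl-1,3,2-dioxaborolan-2-yl)hexan-2-yl]oxy}silane | CC[Si](CC)(CC)OC(C)(C)CC[C@H](Cc1c(OC)cc(OC)cc1OCOC)B1OC(C)(C)C(C)(C)O1
F4 | step 6 | triethyl{[(5R)-5-{[2,4-dimethoxy-6-(methoxymethoxy)phenyl]methyl}-2,6-dimethylhept-6-en-2-yl]oxy}silane | C=C(C)[C@H](CCC(C)(C)O[Si](CC)(CC)CC)Cc1c(OC)cc(OC)cc1OCOC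
F5 | step 12 | 1-{2-hydroxy-3-[(2R)-5-hydroxy-5-methyl-2-(prop-1-en-2-yl)hexyl]-4,6-dimethoxyphenyl}ethan-1-one | C=C(C)[C@H](CCC(C)(C)O)Cc1c(OC)cc(OC)c(C(C)=O)c1O
F6 | step 12 | 2,4-bis(methoxymethoxy)benzaldehyde | COCOc1ccc(C=O)c(OCOC)c1
F7 | step 12 | (2E)-3-[2,4-bis(methoxymethoxy)phenyl]-1-{2-hydroxy-3-[(2R)-5-hydroxy-5-methyl-2-(prop-1-en-2-yl)hexyl]-4,6-dimethoxyphenyl}prop-2-en-1-one | C=C(C)[C@H](CCC(C)(C)O)Cc1c(OC)cc(OC)c(C(=O)/C=C/c2ccc(OCOC)cc2OCOC)c1O
F8 | step 12 | (2R)-2-[2,4-bis(methoxymethoxy)phenyl]-8-[(2R)-5-hydroxy-5-methyl-2-(prop-1-en-2-yl)hexyl]-5,7-dimethoxy-2,3-dihydro-4H-chromen-4-one | C=C(C)[C@H](CCC(C)(C)O)Cc1c(OC)cc(OC)c2c1O[C@@H](c1ccc(OCOC)cc1OCOC)CC2=O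
F9 | step 13 | 5-hydroxy-8-[(2R)-5-hydroxy-5-methyl-2-(prop-1-en-2-yl)hexyl]-7-methoxy-4H-chromen-4-one | C=C(C)[C@H](CCC(C)(C)O)Cc1c(OC)cc(O)c2c1OC=CC2=O
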